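We must choose which recipe gets the next 4.0 min of reactor time: lean and cool as in south-west, or rich with a hot start as in north-west.

| setting | dawn | dusk | south-west | north-west |
|---|---|---|---|---|
| starting material | 0.094 M | 0.22 M | 0.12 M | 0.25 M |
| reagent | 0.225 M | 0.225 M | 0.225 M | 0.225 M |
| initiator | 38 mM | 38 mM | 38 mM | 38 mM |
| temperature | 55 °C | 66 °C |  |  |
| remark | run made earlier | run made earlier | at 50 °C throughout | at 70 °C until 2.0 min, from then on at 50 °C |
| time |  |  | 4.0 min | 4.0 min |

| run | time / min | product / % | starting material / % |
|---|---|---|---|
| dawn | 1.00 | 33.2 | 66.8 |
| dawn | 2.00 | 56.2 | 44.2 |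
| dawn | 3.00 | 71.9 | 28.0 |
| dawn | 4.00 | 81.8 | 17.8 |
| dawn | 5.00 | 88.8 | 10.4 |
| dawn | 6.00 | 93.1 | 6.4 |
| dusk | 0.200 | 11.1 | 88.9 |
| dusk | 0.500 | 25.6 | 73.9 |
| dusk | 1.00 | 44.6 | 55.1 |
| dusk | 1.50 | 58.7 | 41.5 |
| dusk | 2.00 | 69.3 | 30.2 |
| dusk | 3.00 | 84.3 | 16.1 |

(standard deviation of a reading: 0.5 percentage points)

- which one finishes higher in amount of product, in percent of the starting material charged ("neither" within 2 percentage points) (south-west / north-west / neither)
- amount of product at the end, in percent of the starting material charged, south-west
- amount of product at the end, in percent of the starting material charged, north-west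

- in percentages every species weighs as the starting material in it: one ended chains A counts as two
- on the list of suspects stand: initiator -> 2 initiating radical; starting material + initiating radical -> capped initiator + first chain carrier; reagent + first chain carrier -> product + second chain carrier; starting material + second chain carrier -> released group + first chain carrier; 2 first chain carrier -> ended chains A; 2 second chain carrier -> ended chains B

A ratio from which time drops out tells how much room each recipe has, but not how far it gets in 4.0 min. Product and starting material still add up to the charge within the scatter, 99.5% at the last dawn reading and 100% at the last dusk reading, so one product appears per starting material lost. The suspect step that makes product takes one reagent, so if that step is its source, reagent lost over product gained is one at each moment, and temperature and time cancel.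

North-west's reagent ceiling is therefore 90.0%: the ceiling C, reagent charge over starting material charge, is the most product the reagent can pay for, in percent of the starting material charged. Reagent is the limiting reagent there. South-west's C is 188%, above the whole charge, so starting material limits it and its room has to be filled by pace. But south-west is colder than dawn, which held 81.8% at 4.00 min, and north-west's C stands higher than that reading. Dusk, cooler than north-west's first stage, already held 69.3% at 2.00 min. C stands higher for south-west, so our choice rests on pace in the hot first stage and not on the ratio: we would charge north-west.

The forecast says north-west, with 77.5% against 61.5% for south-west, and holds for north-west that “reagent is limiting (90% ceiling)”.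

The flasks give north-west: 77.3% against 63.0% in south-west, within the forecast's tolerance.

    initiator → 2 initiating radical (k = 5.18 × 10⁻⁵ s⁻¹, Ea = 110 kJ mol⁻¹)
    starting material + initiating radical → capped initiator + first chain carrier (k = 5.51 × 10⁶ L mol⁻¹ s⁻¹, Ea = 26.0 kJ mol⁻¹)
    reagent + first chain carrier → product + second chain carrier (k = 1.79 × 10⁵ L mol⁻¹ s⁻¹, Ea = 23.0 kJ mol⁻¹)
    starting material + second chain carrier → released group + first chain carrier (k = 2.95 × 10⁵ L mol⁻¹ s⁻¹, Ea = 33.0 kJ mol⁻¹)
    2 first chain carrier → ended chains A (k = 3.00 × 10⁸ L mol⁻¹ s⁻¹, Ea = 13.0 kJ mol⁻¹)
    2 second chain carrier → ended chains B (k = 2.00 × 10⁸ L mol⁻¹ s⁻¹, Ea = 13.0 kJ mol⁻¹)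
    (constants at 70 °C)

In south-west at 4.00 min, starting material goes through its step with second chain carrier 550 times as fast as through capping by initiating radical. North-west ends below its C, which puts its reagent left at 14.1%, and the flask holds 14%; at 40.0 min its product stands at 90.0%, with reagent at 0.0201%, and south-west's product stands at >99.9%, the order of the two C. The flask like south-west read at 6.0 min has C of 188%, so its 78.8% of product should leave 58.1% of the reagent; the computed flask holds 58%.

All runs are simulated for substances that don't exist.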